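**Assumptions (one line each)**
- The target is the 3-O-(3,4-dimethoxybenzoyl) ester of rohitukine. Both of its stereocentres are (3S,4R), and the 3-OH and 4-aryl groups are cis.
- N-Boc-3,4-epoxypiperidine (racemic) and 1,3,5-trimethoxybenzene are commercial.
- The Ru-TsDPEN catalyst enantiomer is chosen to give the (3S,4R) alcohol.

**Retrosynthesis**
1. Chrotacumine D is the veratroyl ester of rohitukine, made in the last step by chemoselective O-acylation of the free 3-OH.
2. The chromone (pyranone) ring is the last ring formed, by Claisen/cyclodehydration onto a 2'-hydroxyacetophenone. That ketone comes from Friedel–Crafts acetylation of the 2,4,6-trimethoxyphenyl group, which also demethylates one ortho OMe.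
3. The cis-(3S,4R)-3-hydroxy-4-arylpiperidine is made by Ru-catalysed asymmetric transfer hydrogenation with dynamic kinetic resolution (ATH-DKR) of a racemic 4-aryl-3-piperidone. This sets both stereocentres in one step from racemic material and avoids resolution and inversion.
4. The ketone comes from oxidation of the trans alcohol, which is made by BF3-assisted opening of commercial N-Boc-3,4-epoxypiperidine with lithiated 1,3,5-trimethoxybenzene. The piperidine ring is therefore purchased, and the aryl and chromone rings are added in that order.

---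

**Step 1**
Reactants: 1 (1,3,5-trimethoxybenzene); 2 (rac-N-Boc-3,4-epoxypiperidine)
Product: 3 (rac-trans-N-Boc-3-hydroxy-4-(2,4,6-trimethoxyphenyl)piperidine)
Conditions: 1, n-BuLi, THF, 0 °C→rt, 2 h; then −78 °C, BF3·OEt2, then 2, −78→−20 °C
Reagents that add atoms: none
Why: BF3-promoted organolithium epoxide opening (Yamamoto-type). Attack at C4 is trans-diaxial (Fürst–Plattner), giving the trans-3-ol as a racemate. The stereochemistry is erased in the next step, so it does not matter here.

**Step 2**
Reactants: 3
Product: 4 (rac-N-Boc-3-oxo-4-(2,4,6-trimethoxyphenyl)piperidine)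
Conditions: Dess–Martin periodinane, NaHCO3, CH2Cl2, 0 °C→rt
Reagents that add atoms: none
Why: Mild oxidation of a secondary alcohol. Boc and the aryl methyl ethers are untouched, and the configurationally labile α-aryl C4 is allowed to racemise.

**Step 3**
Reactants: 4
Product: 5 ((3S,4R)-cis-N-Boc-3-hydroxy-4-(2,4,6-trimethoxyphenyl)piperidine)
Conditions: RuCl(TsDPEN)(p-cymene) (2 mol%; the enantiomer that delivers the (3S,4R) product), HCO2H/Et3N (5:2), CH2Cl2, 40 °C, 48 h
Reagents that add atoms: none (the formate only supplies H)
Why: Noyori–Ikariya ATH with DKR. Proposed new method: the acidic, benzylic α-aryl C4–H epimerises through the enol under formate/Et3N, the same lability that makes the ketone epimerise under Swern conditions. The chiral Ru–H reduces one ketone enantiomer faster, and hydride delivery from the face that puts OH cis to the 4-aryl group sets C3 and C4 together. The closest known reaction is Ru-TsDPEN ATH-DKR of α-substituted cyclic ketones and β-keto esters.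

**Step 4**
Reactants: 5
Product: 6 ((3S,4R)-1-methyl-4-(2,4,6-trimethoxyphenyl)piperidin-3-ol)
Conditions: LiAlH4, THF, 65 °C, 4 h
Reagents that add atoms: none (hydride only)
Why: Reduction of an N-Boc carbamate to N-CH3. The C–O, aryl methyl ether and stereocentres are not affected.

**Step 5**
Reactants: 6; 7 (acetic anhydride)
Product: 8 ((3S,4R)-3-acetoxy-4-(3-acetyl-2-hydroxy-4,6-dimethoxyphenyl)-1-methylpiperidine)
Conditions: 7, BF3·OEt2, 70 °C, 3 h; then aq. K2CO3, EtOH, 50 °C
Reagents that add atoms: Ac2O, CC(=O)OC(C)=O
Why: BF3-mediated Friedel–Crafts acetylation of the electron-rich arene. The BF2 chelate of the new ketone cleaves the most hindered ortho OMe, the one next to the piperidinyl group, which gives the 2'-OH that will become O1. The 3-OH is acetylated on the way, and the stereocentres are not touched.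

**Step 6**
Reactants: 8; 9 (ethyl acetate)
Product: 10 ((3S,4R)-1-(2-hydroxy-4,6-dimethoxy-3-(3-hydroxy-1-methylpiperidin-4-yl)phenyl)butane-1,3-dione)
Conditions: NaH (6 equiv), 9 (10 equiv), THF, 65 °C, 6 h; then aq. NH4Cl
Reagents that add atoms: EtOAc, CC(=O)OCC
Why: Claisen condensation of the phenoxide/ketone enolate with EtOAc gives the 1,3-diketone. Alkoxide generated in situ removes the O-acetate, and any residue is removed in step 7.

**Step 7**
Reactants: 10
Product: 11 (5,7-dimethoxy-2-methyl-8-[(3S,4R)-3-hydroxy-1-methylpiperidin-4-yl]chromone)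
Conditions: 6 M HCl, EtOH, 80 °C, 6 h; then basify to pH 9
Reagents that add atoms: none
Why: Acid-catalysed cyclodehydration of the o-hydroxyaryl 1,3-diketone (Kostanecki/Baker–Venkataraman type) forms the pyranone ring, and the same conditions hydrolyse any leftover acetate. The non-activated sp3 stereocentres survive.

**Step 8**
Reactants: 11
Product: 12 (rohitukine, 5,7-dihydroxy-2-methyl-8-[(3S,4R)-3-hydroxy-1-methylpiperidin-4-yl]chromone)
Conditions: pyridine·HCl, neat, 180 °C, 2 h
Reagents that add atoms: none
Why: Pyridinium chloride cleaves both aryl methyl ethers (the 5-OMe is assisted by the carbonyl). The secondary alcohol and the amine survive, as in the standard flavopiridol end-game, and no C–H stereocentre can epimerise.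

**Step 9**
Reactants: 12; 13 (3,4-dimethoxybenzoyl chloride)
Product: 14 (chrotacumine D)
Conditions: 13 (2 equiv), CF3CO2H, 25 °C, 16 h; then aq. NaHCO3
Reagents that add atoms: veratroyl chloride, COc1ccc(C(=O)Cl)cc1OC
Why: Under strongly acidic conditions the amine is protonated and the poorly nucleophilic, chelated or vinylogous-acid phenols do not acylate. The aliphatic 3-OH is acylated through the mixed anhydride, with retention at C3.

---

**Final check**
- The target SMILES has a piperidine ring with a 3-O-veratroyl ester, an N-methyl group, a C4 linkage to C8 of a 5,7-dihydroxy-2-methylchromone, and (3S,4R) configuration with cis OH and aryl.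
- Compound 14 is written with the same atom order and tags as the target, so the stereochemistry matches exactly.
- C3 and C4 are set once, in step 3, and no later step touches them (LiAlH4, BF3/Ac2O, HCl and pyridine·HCl do not epimerise them).
- Atom balance holds at every step. In step 5, two acetyl groups are added and one methyl is lost. In step 6, one CH2C(=O) unit is added and the acetate is lost. In step 7, water is lost. In step 8, two methyl groups are lost.

**Compound list**

| No. | Name | SMILES | Role |
|---|---|---|---|
| 1 | 1,3,5-trimethoxybenzene | COc1cc(OC)cc(OC)c1 | starting material |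
| 2 | rac-tert-butyl 7-oxa-3-azabicyclo[4.1.0]heptane-3-carboxylate | CC(C)(C)OC(=O)N1CCC2OC2C1 | starting material |
| 3 | rac-trans-N-Boc-3-hydroxy-4-(2,4,6-trimethoxyphenyl)piperidine (one enantiomer drawn) | O[C@H]1CN(C(=O)OC(C)(C)C)CC[C@@H]1c2c(OC)cc(OC)cc2OC | intermediate |
| 4 | rac-N-Boc-3-oxo-4-(2,4,6-trimethoxyphenyl)piperidine | O=C1CN(C(=O)OC(C)(C)C)CCC1c2c(OC)cc(OC)cc2OC | intermediate |
| 5 | (3S,4R)-N-Boc-3-hydroxy-4-(2,4,6-trimethoxyphenyl)piperidine | O[C@@H]1CN(C(=O)OC(C)(C)C)CC[C@@H]1c2c(OC)cc(OC)cc2OC | intermediate |
| 6 | (3S,4R)-1-methyl-4-(2,4,6-trimethoxyphenyl)piperidin-3-ol | O[C@@H]1CN(C)CC[C@@H]1c2c(OC)cc(OC)cc2OC | intermediate |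
| 7 | acetic anhydride | CC(=O)OC(C)=O | starting material |
| 8 | (3S,4R)-3-acetoxy-4-(3-acetyl-2-hydroxy-4,6-dimethoxyphenyl)-1-methylpiperidine | CC(=O)O[C@@H]1CN(C)CC[C@@H]1c2c(O)c(C(C)=O)c(OC)cc2OC | intermediate |
| 9 | ethyl acetate | CC(=O)OCC | starting material |
| 10 | (3S,4R)-1,3-diketone with free 3-OH and 2'-OH | O[C@@H]1CN(C)CC[C@@H]1c2c(O)c(C(=O)CC(C)=O)c(OC)cc2OC | intermediate |
| 11 | 5,7-dimethoxy-2-methyl-8-[(3S,4R)-3-hydroxy-1-methylpiperidin-4-yl]chromone | O[C@@H]1CN(C)CC[C@@H]1c2c(OC)cc(OC)c3c(=O)cc(C)oc23 | intermediate |
| 12 | rohitukine | O[C@@H]1CN(C)CC[C@@H]1c2c(O)cc(O)c3c(=O)cc(C)oc23 | intermediate |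
| 13 | 3,4-dimethoxybenzoyl chloride | COc1ccc(C(=O)Cl)cc1OC | starting material |
| 14 | chrotacumine D | COc1ccc(C(=O)O[C@@H]2CN(C)CC[C@@H]2c2c(O)cc(O)c3c(=O)cc(C)oc23)cc1OC | target |

**Total steps:** 9. **Longest linear sequence:** 9 (from 2 and 1).

**Three steps most likely to fail**
1. **Step 3 (ATH-DKR).** Racemisation of the hindered, electron-rich α-aryl ketone may be slower than reduction, which would erode ee or cis/trans selectivity.
   - Fallback: reduce racemic 4 with L-Selectride to the cis racemate (equatorial hydride attack), then resolve at the N-methyl stage by dibenzoyl-tartrate crystallisation or chiral SFC. Alternatively, run a ketoreductase-panel DKR at pH 8.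
2. **Step 1 (hindered ArLi/BF3 epoxide opening).** The C4/C3 regioselectivity may be poor, the aryl anion may attack the Boc group, and the yield may be low.
   - Fallback: condense TMB with N-methyl-4-piperidone (AcOH/HCl) to the 4-aryl-tetrahydropyridine, then hydroborate and oxidise to the trans-3-ol and Swern-oxidise to the N-methyl ketone. Feed that ketone into the DKR and skip the LiAlH4 step.
3. **Step 9 (chemoselective O-acylation).** The 7-OH may be acylated, or the hindered cis-axial alcohol may react sluggishly.
   - Fallback: tri-acylate 12 with excess veratroyl chloride, Et3N and DMAP, then selectively cleave the phenolic aryl esters with pyrrolidine or NH3/MeOH, leaving the hindered alkyl ester.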